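The sulfone is cut at both carbon–sulfur bonds. The sulfonyl sulfur lies between the exocyclic benzylic CH2 on C1 of the fully substituted benzene ring and the S-methyl carbon, so sulfur dioxide can serve as a two-ended linchpin. In a single flask a benzylzinc reagent (nucleophilic CH2), SO2 from DABSO and iodomethane are joined, creating the CH2–S and S–CH3 bonds without touching the three aryl C–Br bonds. The precursor is the fully substituted benzyl bromide carrying bromine at C2, C3 and C6 and a dimethyl-protected catechol at C4/C5. It is reached by exhaustive ring bromination and benzylic bromination of 3,4-dimethoxytoluene, and BBr3 then frees the catechol.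

Key step: step 3

Remark: the target has no stereocentre or other stereogenic element, so the SMILES defines one achiral compound and no step has to control configuration.

Step 1
Reactants: 1 3,4-dimethoxytoluene
Product: 2 2,3,6-tribromo-4,5-dimethoxytoluene (1,2,4-tribromo-5,6-dimethoxy-3-methylbenzene)
Conditions: Br2 (4 equiv), Fe powder (cat.), CH2Cl2, 0 °C → reflux, dark
Reagents that add atoms: bromine, BrBr
Why: Lewis-acid-catalysed electrophilic aromatic bromination, in which the two methoxy groups and the methyl group activate the only three ring C–H positions, so exhaustive substitution can converge on one product only, and exclusion of light suppresses benzylic bromination.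

Step 2
Reactants: 2 2,3,6-tribromo-4,5-dimethoxytoluene
Product: 3 2,3,6-tribromo-4,5-dimethoxybenzyl bromide (1,2,4-tribromo-3-(bromomethyl)-5,6-dimethoxybenzene)
Conditions: NBS (1.05 equiv), AIBN (cat.), PhCF3, 85 °C
Reagents that add atoms: N-bromosuccinimide, O=C1CCC(=O)N1Br
Why: Wohl–Ziegler radical bromination at the only benzylic C–H site of a ring that has no aromatic hydrogen left, with the two flanking bromines slowing a second hydrogen abstraction so that near-stoichiometric NBS should stop at the monobromide.

Step 3
Reactants: 3 2,3,6-tribromo-4,5-dimethoxybenzyl bromide; 4 DABSO (DABCO bis(sulfur dioxide) adduct); 5 iodomethane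
Product: 8 2,3,6-tribromo-4,5-dimethoxybenzyl methyl sulfone, via benzylzinc bromide 6 (not isolated), via zinc sulfinate 7 (not isolated)
Conditions: Zn dust (activated), LiCl, THF, 0 °C → rt; decant from excess Zn; DABSO (0.6 equiv), THF, rt; then MeI (3 equiv), DMSO, rt
Reagents that add atoms: sulfur dioxide delivered from DABSO 4, C1CN2CCN1CC2.O=S=O.O=S=O; iodomethane 5, CI
Why: Oxidative insertion of zinc into the weak sp3 benzylic C–Br bond of 3 (LiCl helping to clear the organozinc from the metal surface) reverses the polarity of the CH2 carbon and gives benzylzinc 6, which attacks the electrophilic sulfur of SO2 released from DABSO to give zinc sulfinate 7, and SN2 attack of the sulfinate sulfur on iodomethane then delivers sulfone 8. The closest known reaction type is the one-pot sulfone synthesis from organozinc reagents, DABSO and alkyl halides, that is, sulfinate formation followed by S-alkylation in DMSO. No ring is closed and no stereocentre is formed. The step needs insertion at the benzylic bromide in the presence of three aryl C–Br bonds, which the large gap in bond strength should secure, because electron-rich aryl bromides need a transition metal or far more forcing conditions to react with zinc dust. Wurtz-type dimerisation should be held back by the two bromines flanking the CH2 group together with slow addition at 0 °C, and removing unreacted zinc before SO2 is introduced prevents its reduction to dithionite. S- over O-methylation of the ambident sulfinate is secured by the soft electrophile in a dipolar aprotic solvent, and the excess of iodomethane covers the part consumed by liberated DABCO.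

Step 4
Reactants: 8 2,3,6-tribromo-4,5-dimethoxybenzyl methyl sulfone
Product: 10 2,3,6-tribromo-4,5-dihydroxybenzyl methyl sulfone (3,4,6-tribromo-5-[(methylsulfonyl)methyl]benzene-1,2-diol), via cyclic bromoborate 9 (not isolated)
Conditions: BBr3 (4 equiv), CH2Cl2, −78 °C → rt; then H2O, 0 °C
Reagents that add atoms: none
Why: Lewis-acid ether cleavage with boron tribromide, in which boron coordinates each methoxy oxygen and bromide removes the methyl group by SN2 to leave the two neighbouring oxygens tied up as cyclic borate 9, which water hydrolyses to the catechol, while the sulfone and the aryl C–Br bonds are inert to the reagent.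

Compound list
1 | 3,4-dimethoxytoluene | Cc1ccc(OC)c(OC)c1 | starting material
2 | 2,3,6-tribromo-4,5-dimethoxytoluene | Cc1c(Br)c(OC)c(OC)c(Br)c1Br | intermediate
3 | 2,3,6-tribromo-4,5-dimethoxybenzyl bromide | BrCc1c(Br)c(OC)c(OC)c(Br)c1Br | intermediate
4 | DABSO (DABCO bis(sulfur dioxide) adduct) | C1CN2CCN1CC2.O=S=O.O=S=O | starting material
5 | iodomethane | CI | starting material
6 | (2,3,6-tribromo-4,5-dimethoxybenzyl)zinc bromide | Br[Zn]Cc1c(Br)c(OC)c(OC)c(Br)c1Br | intermediate
7 | bromozinc (2,3,6-tribromo-4,5-dimethoxyphenyl)methanesulfinate | O=S(O[Zn]Br)Cc1c(Br)c(OC)c(OC)c(Br)c1Br | intermediate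
8 | 2,3,6-tribromo-4,5-dimethoxybenzyl methyl sulfone | CS(=O)(=O)Cc1c(Br)c(OC)c(OC)c(Br)c1Br | intermediate
9 | 2,4,5,7-tetrabromo-6-[(methylsulfonyl)methyl]-1,3,2-benzodioxaborole | CS(=O)(=O)Cc1c(Br)c2OB(Br)Oc2c(Br)c1Br | intermediate
10 | 2,3,6-tribromo-4,5-dihydroxybenzyl methyl sulfone (3,4,6-tribromo-5-[(methylsulfonyl)methyl]benzene-1,2-diol) | CS(=O)(=O)Cc1c(Br)c(O)c(O)c(Br)c1Br | target

Total step count: 4
Longest linear sequence: 4 steps (1 → 2 → 3 → 8 → 10)

Steps most likely to fail

Step 3. The benzylic organozinc may dimerise at the metal surface, be protonated before it meets SO2, or be formed alongside slow reduction of an aryl C–Br bond. The S-methylation may also stall if liberated DABCO consumes the iodomethane. The fallback sets out from 3 and abandons the organometallic: heating 3 with sodium methanesulfinate in DMF at 60–80 °C should displace the benzylic bromide by SN2 at sulfur. The methyl group is then already on sulfur, and the route is rejoined at 8. This detour makes no compound outside the list (F0).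

Step 1. The third bromination may stall, because the ring is by then deactivated and the last open position is crowded, or the iron bromide/HBr medium may begin to cleave a methyl ether. The fallback sets out from 1 and brominates the far more activated free catechol instead. Demethylation of 1 with BBr3 in CH2Cl2 should give 4-methylcatechol F1 (also a commercial compound). Bromine (about 3.3 equiv) in acetic acid at room temperature should then fill all three ring positions to give 3,4,6-tribromo-5-methylbenzene-1,2-diol F2. Double O-methylation with iodomethane and K2CO3 in DMF rejoins the route at 2.

Step 2. The radical chain may give incomplete conversion together with a second bromination at the benzylic carbon, leaving a mixture that is hard to separate. The fallback sets out from 2 and deliberately drives the bromination past the monobromide with excess NBS (about 2.5 equiv, AIBN, PhCF3, reflux) until no 2 remains. This gives material rich in 1,2,4-tribromo-3-(dibromomethyl)-5,6-dimethoxybenzene F3. Treating the crude product with diethyl phosphite and iPr2NEt in THF at 0 °C to room temperature should remove one bromine from the gem-dibromide only, so all material converges on 3.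

Further compounds
F0 | step 3 | none | none
F1 | step 1 | 4-methylbenzene-1,2-diol (4-methylcatechol) | Cc1ccc(O)c(O)c1
F2 | step 1 | 3,4,6-tribromo-5-methylbenzene-1,2-diol | Cc1c(Br)c(O)c(O)c(Br)c1Br
F3 | step 2 | 1,2,4-tribromo-3-(dibromomethyl)-5,6-dimethoxybenzene | BrC(Br)c1c(Br)c(OC)c(OC)c(Br)c1Br
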